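## Retrosynthetic overview

1. Numbering: unit A = C1, O2, C3, C4, C4a, C5–C8, C8a; unit B (lactone) primed; the CH(CH3) linker joins C7 and C7'. Feature used: in carbocycle A the atoms C6–C7–C8 are an enolised 2-alkyl-1,3-dione (oxygens on C6 and C8 flank the linker-bearing C7), so this ring is a dehydrogenated 2,4,5-trisubstituted cyclohexane-1,3-dione.
2. Target 28 ⇐ hexa-ol 26 (C1 put on C8a with orthoformate, O2–C1 closure) ⇐ resorcinol 25 ⇐ dione 22 (dehydrogenation through its bis-silyl dienol ether).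
3. Dione 22 ⇐ ketone 20 (C5, C6, C7, with the linker centre and unit B) + enoate 6 (C4a, C8a, C8, with C3/C4): Michael bond C5–C4a, Claisen bond C7–C8.
4. Ketone 20 ⇐ CuH 1,4-reduction of aryl enone 18 ⇐ Suzuki coupling of C7'-bromo lactone 15 with boryl enone 17. Lactone 13 ⇐ resorcylate 11 ⇐ malonate Michael–Dieckmann annulation on enone 8.
5. Enoate 6 and enone 8 ⇐ aldehyde 4 ⇐ Fráter–Seebach methylation of methyl (R)-3-hydroxybutanoate, which sets both C3/C4 and C3'/C4'. Ring order: carbocycle B, lactone ring, carbocycle A, pyran ring of A.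

Key step: step 14

Remark: the target is drawn as the 6-hydroxy-8-oxo tautomer of the quinone methide, which equilibrates with the 8-hydroxy-6-oxo form, and the route is taken to deliver this equilibrating compound; the linker descriptor is S in 19–22, 25 and 26 and R in 28 only because the CIP ranking of the two rings changes.

## Route

Step 1
Reactants: 1 methyl (R)-3-hydroxybutanoate
Product: 2 methyl (2R,3R)-3-hydroxy-2-methylbutanoate
Conditions: LDA (2.2 equiv), THF, −78 → −20 °C; MeI, DMPU, −78 → 0 °C; aq. NH4Cl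
Reagents that add atoms: iodomethane (CI)
Why: Fráter–Seebach alkylation, in which the chelated dilithio alkoxide-enolate is methylated on the face anti to the C3 methyl group, so the new centre is set as R (anti, 2R,3R) by the existing carbinol centre.

Step 2
Reactants: 2 methyl (2R,3R)-3-hydroxy-2-methylbutanoate
Product: 3 methyl (2R,3R)-3-(benzyloxy)-2-methylbutanoate
Conditions: benzyl 2,2,2-trichloroacetimidate (1.5 equiv), TfOH (5 mol%), CH2Cl2/cyclohexane, 0 °C → rt
Reagents that add atoms: benzyl 2,2,2-trichloroacetimidate (N=C(OCc1ccccc1)C(Cl)(Cl)Cl)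
Why: Acid-catalysed O-benzylation with the trichloroacetimidate avoids the basic conditions that would cause retro-aldol cleavage, elimination or epimerisation of the β-hydroxy ester.

Step 3
Reactants: 3 methyl (2R,3R)-3-(benzyloxy)-2-methylbutanoate
Product: 4 (2R,3R)-3-(benzyloxy)-2-methylbutanal
Conditions: DIBAL-H (1.1 equiv), CH2Cl2, −78 °C; MeOH, Rochelle salt; crude aldehyde used at once
Reagents that add atoms: none
Why: Partial reduction of the ester with DIBAL-H stops at the aluminium hemiacetal (held by the β-benzyloxy oxygen) at −78 °C, and immediate use of the aldehyde guards the α-centre against epimerisation.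

Step 4
Reactants: 4 (2R,3R)-3-(benzyloxy)-2-methylbutanal; 5 methyl (triphenyl-λ5-phosphanylidene)acetate
Product: 6 methyl (2E,4S,5R)-5-(benzyloxy)-4-methylhex-2-enoate
Conditions: CH2Cl2, rt
Reagents that add atoms: none
Why: Wittig olefination with a stabilised ylide is E-selective and essentially neutral, so the α-stereocentre of the aldehyde is carried into C4 unchanged.

Step 5
Reactants: 4 (2R,3R)-3-(benzyloxy)-2-methylbutanal; 7 3-(triphenyl-λ5-phosphanylidene)butan-2-one
Product: 8 (3E,5S,6R)-6-(benzyloxy)-3,5-dimethylhept-3-en-2-one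
Conditions: toluene, 90–100 °C
Reagents that add atoms: none
Why: Wittig olefination with the α-methyl keto ylide gives the trisubstituted E-enone that carries the future C5' methyl and C6'/C7' carbons, again without base strong enough to epimerise the allylic centre.

Step 6
Reactants: 8 (3E,5S,6R)-6-(benzyloxy)-3,5-dimethylhept-3-en-2-one; 9 dimethyl malonate
Product: 10 methyl 2-[(2S,3R)-3-(benzyloxy)butan-2-yl]-3-methyl-4,6-dioxocyclohexane-1-carboxylate (ring centres unspecified, enol tautomers)
Conditions: NaOMe (1.2 equiv), dimethyl malonate (1.3 equiv), MeOH, reflux; 1 M HCl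
Reagents that add atoms: none
Why: Malonate adds to the enone β-carbon (Michael) and the methyl-ketone enolate then closes onto a malonate ester (Dieckmann-type Claisen, 6-exo-trig), the classical dihydroresorcinol ester synthesis, in which the roles of the partners fix the ring B substitution pattern, the malonate buffer keeps the medium too weakly basic to enolise the allylic centre, and the new ring centres are erased in step 7.

Step 7
Reactants: 10 methyl 2-[(2S,3R)-3-(benzyloxy)butan-2-yl]-3-methyl-4,6-dioxocyclohexane-1-carboxylate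
Product: 11 methyl 2-[(2S,3R)-3-(benzyloxy)butan-2-yl]-4,6-dihydroxy-3-methylbenzoate
Conditions: Br2 (1.0 equiv), DMF, 0 °C → rt, then 80 °C
Reagents that add atoms: none
Why: Bromination at the carbon between the two carbonyl groups followed by loss of two molecules of HBr through the enol forms is the standard oxidative aromatisation of 4-carbomethoxycyclohexane-1,3-diones to 2,4-dihydroxybenzoates, and one equivalent of bromine leaves the new resorcinol unbrominated.

Step 8
Reactants: 11 methyl 2-[(2S,3R)-3-(benzyloxy)butan-2-yl]-4,6-dihydroxy-3-methylbenzoate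
Product: 13 (3R,4S)-6,8-dihydroxy-3,4,5-trimethylisochroman-1-one, via hydroxy ester 12 (not isolated)
Conditions: H2 (1 atm), 10% Pd/C, MeOH, rt; filter; p-TsOH·H2O (10 mol%), toluene, 80 °C
Reagents that add atoms: none
Why: Hydrogenolysis of the alkyl benzyl ether frees the C3' hydroxyl, which lactonises onto the ortho ester under acid to the six-membered dihydroisocoumarin by acyl substitution, so C3' and C4' are not touched.

Step 9
Reactants: 13 (3R,4S)-6,8-dihydroxy-3,4,5-trimethylisochroman-1-one
Product: 14 (3R,4S)-7-bromo-6,8-dihydroxy-3,4,5-trimethylisochroman-1-one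
Conditions: NBS (1.0 equiv), MeCN, 0 °C, dark
Reagents that add atoms: N-bromosuccinimide (O=C1CCC(=O)N1Br)
Why: Electrophilic bromination can only occur at C7', the single free ring position, which is ortho to both hydroxyl groups.

Step 10
Reactants: 14 (3R,4S)-7-bromo-6,8-dihydroxy-3,4,5-trimethylisochroman-1-one
Product: 15 (3R,4S)-6,8-bis(benzyloxy)-7-bromo-3,4,5-trimethylisochroman-1-one
Conditions: BnBr (2.5 equiv), K2CO3 (3 equiv), DMF, 60 °C
Reagents that add atoms: benzyl bromide (BrCc1ccccc1)
Why: Williamson benzylation of both phenols under anhydrous carbonate conditions (warming overcomes the hydrogen bond of the C8' hydroxyl) gives ethers that survive strong base and are later removed by hydrogenolysis.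

Step 11
Reactants: 16 hex-4-yn-3-one
Product: 17 (4Z)-5-(4,4,5,5-tetramethyl-1,3,2-dioxaborolan-2-yl)hex-4-en-3-one
Conditions: B2pin2 (1.1 equiv), CuCl (5 mol%), Xantphos (5 mol%), NaOt-Bu (10 mol%), MeOH (2 equiv), THF, rt
Reagents that add atoms: bis(pinacolato)diboron (CC1(C)OB(OC1(C)C)B1OC(C)(C)C(C)(C)O1)
Why: Copper-catalysed conjugate borylation of the ynone proceeds by syn borylcupration with boron at the β-carbon and protonation by methanol, giving the β-boryl enone with boron trans to the carbonyl group.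

Step 12
Reactants: 15 (3R,4S)-6,8-bis(benzyloxy)-7-bromo-3,4,5-trimethylisochroman-1-one; 17 (4Z)-5-(4,4,5,5-tetramethyl-1,3,2-dioxaborolan-2-yl)hex-4-en-3-one
Product: 18 (3R,4S)-6,8-bis(benzyloxy)-3,4,5-trimethyl-7-[(2E)-4-oxohex-2-en-2-yl]isochroman-1-one
Conditions: Pd(OAc)2 (5 mol%), SPhos (10 mol%), K3PO4 (3 equiv), toluene/H2O (10:1), 80 °C
Reagents that add atoms: none
Why: Suzuki–Miyaura coupling with a dialkylbiarylphosphine ligand tolerates the di-ortho-alkoxy aryl bromide and transfers the alkenyl group with retention, so the aryl group ends trans to the carbonyl (E) and the hindered lactone is left intact.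

Step 13
Reactants: 18 (3R,4S)-6,8-bis(benzyloxy)-3,4,5-trimethyl-7-[(2E)-4-oxohex-2-en-2-yl]isochroman-1-one
Product: 20 (3R,4S)-6,8-bis(benzyloxy)-3,4,5-trimethyl-7-[(2S)-4-oxohexan-2-yl]isochroman-1-one, via silyl enol ether 19 (not isolated)
Conditions: Cu(OAc)2·H2O (5 mol%), (S)-DTBM-SEGPHOS (5 mol%), (EtO)2MeSiH (3 equiv), toluene, 0 °C; then 1 M HCl, THF, rt
Reagents that add atoms: none
Why: Ligand-controlled asymmetric CuH 1,4-hydrosilylation of an acyclic β-aryl-β-methyl enone delivers hydride to the Re face of the β-carbon of the geometrically pure E-enone to set the S linker centre (the ligand antipode is exchanged if a test reduction shows the opposite sense), and the silyl enol ether formed shields the carbonyl from 1,2-reduction until hydrolysis.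

Step 14
Reactants: 20 (3R,4S)-6,8-bis(benzyloxy)-3,4,5-trimethyl-7-[(2S)-4-oxohexan-2-yl]isochroman-1-one; 6 methyl (2E,4S,5R)-5-(benzyloxy)-4-methylhex-2-enoate
Product: 22 5-[(2S,3R)-3-(benzyloxy)butan-2-yl]-2-{(1S)-1-[(3R,4S)-6,8-bis(benzyloxy)-3,4,5-trimethyl-1-oxoisochroman-7-yl]ethyl}-4-methylcyclohexane-1,3-dione, via Michael adduct 21 (not isolated)
Conditions: LDA (1.05 equiv), THF, −78 °C; 6 (1.2 equiv), −78 → −30 °C; then rt → 45 °C; 1 M HCl
Reagents that add atoms: none
Why: The kinetic lithium enolate of 20 forms at the ethyl CH2 (C5), because the other α-CH2 (C7) is screened by the β-branched linker with its 2,6-bis(benzyloxy)aryl group, and it adds 1,4 to the E-enoate 6 to make the C5–C4a bond. On warming, the diisopropylamine present shuttles a proton so that the ester enolate of 21 becomes the C7 ketone enolate, which attacks the ester carbon C8 in a 6-exo-trig Claisen (Dieckmann-type) closure and expels methoxide. The closest known reaction is the consecutive Michael–Claisen synthesis of cyclohexane-1,3-diones from ketones and α,β-unsaturated esters. Deprotonation of the resulting 2-substituted 1,3-dione by the methoxide makes the sequence irreversible and uses up the only nucleophilic base, so the hindered aryl lactone of unit B is not attacked. The new ring centres need no control, since C7 is enolised and C4a/C5 become sp2 on aromatisation, while C3, C4 (no longer activated once the conjugate addition has occurred) and the linker centre are carried through unchanged. The step needs C5-over-C7 enolisation and 1,4-addition over 1,2-addition or γ-deprotonation of 6, which the steric bias of 20, the low temperature of the addition and the absence of free amide base after enolate formation should secure.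

Step 15
Reactants: 22 5-[(2S,3R)-3-(benzyloxy)butan-2-yl]-2-{(1S)-1-[(3R,4S)-6,8-bis(benzyloxy)-3,4,5-trimethyl-1-oxoisochroman-7-yl]ethyl}-4-methylcyclohexane-1,3-dione
Product: 23 (3R,4S)-6,8-bis(benzyloxy)-7-{1-[4-[(2S,3R)-3-(benzyloxy)butan-2-yl]-3-methyl-2,6-bis(trimethylsilyloxy)cyclohexa-1,5-dien-1-yl]ethyl}-3,4,5-trimethylisochroman-1-one (linker centre as in 20; used crude)
Conditions: TMSOTf (2.5 equiv), Et3N (3.5 equiv), CH2Cl2, 0 °C → rt; concentrate, pentane, filter
Reagents that add atoms: trimethylsilyl trifluoromethanesulfonate (C[Si](C)(C)OS(=O)(=O)C(F)(F)F)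
Why: Soft enolisation with TMSOTf/Et3N converts the enolised 1,3-dione into its 1,3-bis(silyloxy)cyclohexa-1,3-diene without any reagent acting at the substituted C7 or at the adjacent linker C–H, and either regioisomer of the dienol ether leads to the same arene.

Step 16
Reactants: 23 bis(trimethylsilyl) dienol ether of 22
Product: 25 (3R,4S)-6,8-bis(benzyloxy)-7-[(1S)-1-{4-[(2S,3R)-3-(benzyloxy)butan-2-yl]-2,6-dihydroxy-3-methylphenyl}ethyl]-3,4,5-trimethylisochroman-1-one, via aryl bis-silyl ether 24 (not isolated)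
Conditions: DDQ (1.1 equiv), 2,4,6-collidine (1.5 equiv), benzene, 5 °C → rt; then MeOH, PPTS (cat.), rt
Reagents that add atoms: none
Why: DDQ abstracts hydride from C4a of the electron-rich silyloxy diene and proton loss gives the aromatic bis-silyl ether (dehydrogenative aromatisation of a cyclohexadiene), a path that never places a leaving group on C7 and so cannot scramble the linker centre, after which methanol cleaves the labile aryl silyl ethers.

Step 17
Reactants: 25 tribenzyl-protected bis-resorcinol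
Product: 26 (3R,4S)-7-[(1S)-1-{2,6-dihydroxy-4-[(2S,3R)-3-hydroxybutan-2-yl]-3-methylphenyl}ethyl]-6,8-dihydroxy-3,4,5-trimethylisochroman-1-one
Conditions: H2 (1 atm), 20% Pd(OH)2/C, EtOAc/MeOH (1:1), rt
Reagents that add atoms: none
Why: Catalytic hydrogenolysis removes the two aryl and the one alkyl benzyl ether under neutral conditions, with the lactone, the phenols and the diarylethane linker inert.

Step 18
Reactants: 26 hexa-ol
Product: 28 dicitrinone H, via ethoxy acetal 27 (not isolated)
Conditions: HC(OEt)3 (10 equiv), TFA (3 equiv), THF, 0 °C → rt; then H2O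
Reagents that add atoms: triethyl orthoformate (CCOC(OCC)OCC)
Why: Acid-catalysed orthoformate formylation occurs at C8a, the only free ring position of either resorcinol (ortho to the C8 and para to the C6 hydroxyl), the C3 hydroxyl closes onto the new carbon to give the cyclic acetal, and loss of ethanol gives the quinone methide, the established closure of 2-(3-hydroxybutan-2-yl)resorcinols to 3,4-dimethylisochromene quinone methides.

## Compound list

1 | methyl (R)-3-hydroxybutanoate | C[C@@H](O)CC(=O)OC | starting material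
2 | methyl (2R,3R)-3-hydroxy-2-methylbutanoate | C[C@@H](O)[C@@H](C)C(=O)OC | intermediate
3 | methyl (2R,3R)-3-(benzyloxy)-2-methylbutanoate | C[C@@H](OCc1ccccc1)[C@@H](C)C(=O)OC | intermediate
4 | (2R,3R)-3-(benzyloxy)-2-methylbutanal | C[C@@H](OCc1ccccc1)[C@@H](C)C=O | intermediate
5 | methyl (triphenyl-λ5-phosphanylidene)acetate | COC(=O)C=P(c1ccccc1)(c1ccccc1)c1ccccc1 | starting material
6 | methyl (2E,4S,5R)-5-(benzyloxy)-4-methylhex-2-enoate | C[C@@H](OCc1ccccc1)[C@@H](C)/C=C/C(=O)OC | intermediate
7 | 3-(triphenyl-λ5-phosphanylidene)butan-2-one | CC(=O)C(C)=P(c1ccccc1)(c1ccccc1)c1ccccc1 | starting material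
8 | (3E,5S,6R)-6-(benzyloxy)-3,5-dimethylhept-3-en-2-one | C[C@@H](OCc1ccccc1)[C@@H](C)/C=C(\C)C(C)=O | intermediate
9 | dimethyl malonate | COC(=O)CC(=O)OC | starting material
10 | methyl 2-[(2S,3R)-3-(benzyloxy)butan-2-yl]-3-methyl-4,6-dioxocyclohexane-1-carboxylate (ring centres unspecified) | COC(=O)C1C(=O)CC(=O)C(C)C1[C@H](C)[C@@H](C)OCc1ccccc1 | intermediate
11 | methyl 2-[(2S,3R)-3-(benzyloxy)butan-2-yl]-4,6-dihydroxy-3-methylbenzoate | COC(=O)c1c(O)cc(O)c(C)c1[C@H](C)[C@@H](C)OCc1ccccc1 | intermediate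
12 | methyl 4,6-dihydroxy-2-[(2S,3R)-3-hydroxybutan-2-yl]-3-methylbenzoate (not isolated) | COC(=O)c1c(O)cc(O)c(C)c1[C@H](C)[C@@H](C)O | intermediate
13 | (3R,4S)-6,8-dihydroxy-3,4,5-trimethylisochroman-1-one | Oc1cc(O)c(C)c2c1C(=O)O[C@H](C)[C@H]2C | intermediate
14 | (3R,4S)-7-bromo-6,8-dihydroxy-3,4,5-trimethylisochroman-1-one | Oc1c(Br)c(O)c(C)c2c1C(=O)O[C@H](C)[C@H]2C | intermediate
15 | (3R,4S)-6,8-bis(benzyloxy)-7-bromo-3,4,5-trimethylisochroman-1-one | Brc1c(OCc2ccccc2)c(C)c2c(c1OCc1ccccc1)C(=O)O[C@H](C)[C@H]2C | intermediate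
16 | hex-4-yn-3-one | CCC(=O)C#CC | starting material
17 | (4Z)-5-(4,4,5,5-tetramethyl-1,3,2-dioxaborolan-2-yl)hex-4-en-3-one | CCC(=O)/C=C(\C)B1OC(C)(C)C(C)(C)O1 | intermediate
18 | (3R,4S)-6,8-bis(benzyloxy)-3,4,5-trimethyl-7-[(2E)-4-oxohex-2-en-2-yl]isochroman-1-one | CCC(=O)/C=C(\C)c1c(OCc2ccccc2)c(C)c2c(c1OCc1ccccc1)C(=O)O[C@H](C)[C@H]2C | intermediate
19 | (3R,4S)-6,8-bis(benzyloxy)-7-[(2S)-4-{[diethoxy(methyl)silyl]oxy}hex-3-en-2-yl]-3,4,5-trimethylisochroman-1-one (not isolated; enol ether geometry unspecified) | CCC(O[Si](C)(OCC)OCC)=C[C@H](C)c1c(OCc2ccccc2)c(C)c2c(c1OCc1ccccc1)C(=O)O[C@H](C)[C@H]2C | intermediate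
20 | (3R,4S)-6,8-bis(benzyloxy)-3,4,5-trimethyl-7-[(2S)-4-oxohexan-2-yl]isochroman-1-one (5-arylhexan-3-one, key-step precursor) | CCC(=O)C[C@H](C)c1c(OCc2ccccc2)c(C)c2c(c1OCc1ccccc1)C(=O)O[C@H](C)[C@H]2C | intermediate
21 | methyl (7S)-3-[(2S,3R)-3-(benzyloxy)butan-2-yl]-7-[(3R,4S)-6,8-bis(benzyloxy)-3,4,5-trimethyl-1-oxoisochroman-7-yl]-4-methyl-5-oxooctanoate (Michael adduct, present as its enolate, not isolated; C3 and C4 unspecified) | COC(=O)CC([C@H](C)[C@@H](C)OCc1ccccc1)C(C)C(=O)C[C@H](C)c1c(OCc2ccccc2)c(C)c2c(c1OCc1ccccc1)C(=O)O[C@H](C)[C@H]2C | intermediate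
22 | 5-[(2S,3R)-3-(benzyloxy)butan-2-yl]-2-{(1S)-1-[(3R,4S)-6,8-bis(benzyloxy)-3,4,5-trimethyl-1-oxoisochroman-7-yl]ethyl}-4-methylcyclohexane-1,3-dione (key-step product; ring centres unspecified, drawn as diketone) | CC1C(=O)C([C@H](C)c2c(OCc3ccccc3)c(C)c3c(c2OCc2ccccc2)C(=O)O[C@H](C)[C@H]3C)C(=O)CC1[C@H](C)[C@@H](C)OCc1ccccc1 | intermediate
23 | bis(trimethylsilyl) dienol ether of 22: (3R,4S)-6,8-bis(benzyloxy)-7-{1-[4-[(2S,3R)-3-(benzyloxy)butan-2-yl]-3-methyl-2,6-bis(trimethylsilyloxy)cyclohexa-1,5-dien-1-yl]ethyl}-3,4,5-trimethylisochroman-1-one (linker centre as in 20) | CC1C(O[Si](C)(C)C)=C([C@H](C)c2c(OCc3ccccc3)c(C)c3c(c2OCc2ccccc2)C(=O)O[C@H](C)[C@H]3C)C(O[Si](C)(C)C)=CC1[C@H](C)[C@@H](C)OCc1ccccc1 | intermediate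
24 | bis(trimethylsilyl) ether of 25 (not isolated; linker centre as in 20) | Cc1c(O[Si](C)(C)C)c([C@H](C)c2c(OCc3ccccc3)c(C)c3c(c2OCc2ccccc2)C(=O)O[C@H](C)[C@H]3C)c(O[Si](C)(C)C)cc1[C@H](C)[C@@H](C)OCc1ccccc1 | intermediate
25 | (3R,4S)-6,8-bis(benzyloxy)-7-[(1S)-1-{4-[(2S,3R)-3-(benzyloxy)butan-2-yl]-2,6-dihydroxy-3-methylphenyl}ethyl]-3,4,5-trimethylisochroman-1-one | Cc1c(O)c([C@H](C)c2c(OCc3ccccc3)c(C)c3c(c2OCc2ccccc2)C(=O)O[C@H](C)[C@H]3C)c(O)cc1[C@H](C)[C@@H](C)OCc1ccccc1 | intermediate
26 | (3R,4S)-7-[(1S)-1-{2,6-dihydroxy-4-[(2S,3R)-3-hydroxybutan-2-yl]-3-methylphenyl}ethyl]-6,8-dihydroxy-3,4,5-trimethylisochroman-1-one | Cc1c(O)c([C@H](C)c2c(O)c(C)c3c(c2O)C(=O)O[C@H](C)[C@H]3C)c(O)cc1[C@H](C)[C@@H](C)O | intermediate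
27 | (3R,4S)-1-ethoxy-6,8-dihydroxy-3,4,5-trimethylisochroman carrying the unit B ethyl group at C7 (cyclic acetal, C1 unspecified, linker centre as in 26, not isolated) | CCOC1O[C@H](C)[C@@H](C)c2c(C)c(O)c([C@H](C)c3c(O)c(C)c4c(c3O)C(=O)O[C@H](C)[C@H]4C)c(O)c12 | intermediate
28 | dicitrinone H | CC1=C2C(=CO[C@H](C)[C@H]2C)C(=O)C([C@H](C)c2c(O)c(C)c3c(c2O)C(=O)O[C@H](C)[C@H]3C)=C1O | target

## Step count and risk

Total steps: 18. Longest linear sequence: 16 (steps 1–3, 5–10, 12–18).

Steps most likely to fail: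

1. Step 14 (key step). Enolisation may occur partly on the C7 side, the enolate may remove the γ-proton of the enoate instead of adding to it (with loss of the C4 configuration or of benzyl alcohol), and the Claisen closure at the hindered C7 may be slow. Fallback, from 20 and 4, returning at 22: the lithium enolate of 20 (LDA, −78 °C) is added to aldehyde 4 to give β-hydroxy ketone F1. Mesylation and DBU elimination give (E)-enone F2. Dimethyl malonate 9 with NaOMe in MeOH then adds to C4a and the C7 enolate closes on a malonate ester to give dione ester F3, with an acidic work-up re-closing any lactone opened by methoxide. Krapcho demethoxycarbonylation (LiCl, wet DMSO, 130 °C) gives 22. The sluggish ketone-enolate Michael addition is thereby replaced by an aldol reaction and a soft malonate addition.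

2. Step 15 (with step 16). The second silylation of the hindered 2-substituted dione may stay incomplete, and in the following dehydrogenation hydride may be taken from the doubly benzylic linker C–H instead of C4a. Fallback, from 22, returning at 26: iodine in refluxing methanol (vinylogous ester formation, iodination and dehydroiodination) aromatises the dione to the regioisomeric resorcinol monomethyl ethers F5 and F6, which are used together. BBr3 (CH2Cl2, −78 → 0 °C) then cleaves the methyl ether and all three benzyl ethers to give 26, by-passing steps 16 and 17.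

3. Step 13. Facial discrimination may be poor at the twisted di-ortho-substituted aryl enone, and the carbonyl group may be over-reduced. Fallback, from 15, returning at 20: Heck coupling of 15 with pent-1-en-3-one (Pd2(dba)3, P(t-Bu)3, Cy2NMe, dioxane, 80 °C) gives (E)-aryl enone F4. Copper-catalysed asymmetric conjugate addition of MeMgBr (CuBr·SMe2, Josiphos-type ligand, t-BuOMe, −75 °C, at which the hindered lactone should be spared) then installs the linker methyl group to give 20. The stereocentre is then set by C–C instead of C–H bond formation.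

Further compounds
F1 | step 14 | (3R,4S)-6,8-bis(benzyloxy)-7-[(2S,7S,8R)-8-(benzyloxy)-6-hydroxy-5,7-dimethyl-4-oxononan-2-yl]-3,4,5-trimethylisochroman-1-one (aldol adduct, C5 and C6 of the chain unspecified) | CC(C(O)[C@H](C)[C@@H](C)OCc1ccccc1)C(=O)C[C@H](C)c1c(OCc2ccccc2)c(C)c2c(c1OCc1ccccc1)C(=O)O[C@H](C)[C@H]2C
F2 | step 14 | (3R,4S)-6,8-bis(benzyloxy)-7-[(2S,5E,7S,8R)-8-(benzyloxy)-5,7-dimethyl-4-oxonon-5-en-2-yl]-3,4,5-trimethylisochroman-1-one | C[C@@H](OCc1ccccc1)[C@@H](C)/C=C(\C)C(=O)C[C@H](C)c1c(OCc2ccccc2)c(C)c2c(c1OCc1ccccc1)C(=O)O[C@H](C)[C@H]2C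
F3 | step 14 | methyl 2-[(2S,3R)-3-(benzyloxy)butan-2-yl]-5-{(1S)-1-[(3R,4S)-6,8-bis(benzyloxy)-3,4,5-trimethyl-1-oxoisochroman-7-yl]ethyl}-3-methyl-4,6-dioxocyclohexane-1-carboxylate (ring centres unspecified) | COC(=O)C1C(=O)C([C@H](C)c2c(OCc3ccccc3)c(C)c3c(c2OCc2ccccc2)C(=O)O[C@H](C)[C@H]3C)C(=O)C(C)C1[C@H](C)[C@@H](C)OCc1ccccc1
F4 | step 13 | (3R,4S)-6,8-bis(benzyloxy)-3,4,5-trimethyl-7-[(1E)-3-oxopent-1-en-1-yl]isochroman-1-one | CCC(=O)/C=C/c1c(OCc2ccccc2)c(C)c2c(c1OCc1ccccc1)C(=O)O[C@H](C)[C@H]2C
F5 | step 15 | 6-O-methyl ether of 25 (methoxy group next to the C5 methyl group) | Cc1c(OC)c([C@H](C)c2c(OCc3ccccc3)c(C)c3c(c2OCc2ccccc2)C(=O)O[C@H](C)[C@H]3C)c(O)cc1[C@H](C)[C@@H](C)OCc1ccccc1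
F6 | step 15 | 8-O-methyl ether of 25 (methoxy group next to C8a) | Cc1c(O)c([C@H](C)c2c(OCc3ccccc3)c(C)c3c(c2OCc2ccccc2)C(=O)O[C@H](C)[C@H]3C)c(OC)cc1[C@H](C)[C@@H](C)OCc1ccccc1
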